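**Plan**

1. Labdane numbering is used (ring A = C1–C5 and C10, ring B = C5–C10, side chain C11–C16, C17 on C8, C20 on C10). The retrosynthesis cuts the two formates, then C11–C12 (Wittig), then the second C4 methyl and C5–H (reductive methylation of a C4=C5 enone), then ring B at C5–C6 and C8–C9.
2. Feature used: ring B holds the allyl unit C6H2–C7H=C8(CH3), whose two ends are bonded to C5 and C9, and these two carbons are held 1,3 to each other by the quaternary C10 of ring A. One 3-silylbut-2-enyl unit can therefore be stitched in by two consecutive allylic transpositions: a [3,3] shift onto C9 (C8–C9), then an SE2' attack of C6 on the ring A carbonyl carbon C5 (C5–C6), which returns the alkene to C7=C8.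
3. Forward order: ring A first (vinylogous ester of 2-methylcyclohexane-1,3-dione, C10 by palladium-catalysed decarboxylative allylation), then ring B in one flask (Ireland–Claisen, then Sakurai), then Li/NH3 reductive methylation, then the side chain by Wittig and diimide, then the bis-formate.
4. Stereochemistry: C10 from the (R)-t-Bu-PHOX allylation; C9 from the Claisen stage under control of C10; C5 (trans ring fusion) from the dissolving-metal reduction; C3 from axial hydride delivery; C13 from (R)-4-methyldihydrofuran-2(3H)-one.

Key step: step 10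

Assumption: in step 4 the (R)-ligand is taken to select the same enolate face as it does with 2-methylcyclohexanone-derived enol carbonates, which gives (R)-7; if the sense is opposite, the (S)-ligand is used.

**Route**

Step 1
Reactants: 1 2-methylcyclohexane-1,3-dione
Product: 2 3-isobutoxy-2-methylcyclohex-2-en-1-one
Conditions: i-BuOH, TsOH·H2O (cat.), PhMe, reflux, Dean–Stark
Reagents that add atoms: 2-methylpropan-1-ol, CC(C)CO
Why: Acid-catalysed O-alkylation of the enolised 1,3-dione with azeotropic removal of water (vinylogous ester formation) should proceed cleanly, and no stereocentre is formed.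

Step 2
Reactants: 2 3-isobutoxy-2-methylcyclohex-2-en-1-one
Product: 4 3-isobutoxy-2,6-dimethylcyclohex-2-en-1-one (racemic), via lithium enolate 3 (not isolated)
Conditions: LiN(i-Pr)2, THF, −78 °C; MeI, −78 → 0 °C
Reagents that add atoms: iodomethane, CI
Why: Kinetic deprotonation of a vinylogous ester takes place at the α' carbon (the future C10) and the enolate is C-methylated (Stork–Danheiser α'-alkylation); the new centre is racemic and becomes sp2 again in step 3.

Step 3
Reactants: 4 3-isobutoxy-2,6-dimethylcyclohex-2-en-1-one
Product: 6 allyl 5-isobutoxy-2,6-dimethylcyclohexa-1,5-dien-1-yl carbonate, via lithium enolate 5 (not isolated)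
Conditions: LiN(i-Pr)2, TMEDA, THF, −78 °C; allyl chloroformate, −78 °C → rt
Reagents that add atoms: allyl chloroformate, C=CCOC(=O)Cl
Why: The fully substituted α' enolate should be acylated on oxygen by the hard chloroformate (enol carbonate formation), which gives the substrate class for decarboxylative allylation; 6 has no stereocentre.

Step 4
Reactants: 6 allyl 5-isobutoxy-2,6-dimethylcyclohexa-1,5-dien-1-yl carbonate
Product: 7 (R)-6-allyl-3-isobutoxy-2,6-dimethylcyclohex-2-en-1-one
Conditions: Pd2(dba)3 (2.5 mol%), (R)-t-Bu-PHOX (6 mol%), PhMe, 25 °C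
Reagents that add atoms: none
Why: In this decarboxylative asymmetric allylic alkylation (Tsuji allylation), ionisation and loss of CO2 give a palladium allyl enolate that recombines inside the chiral phosphinooxazoline pocket, so the ligand selects the enolate face and sets C10 as (R).

Step 5
Reactants: 7 (R)-6-allyl-3-isobutoxy-2,6-dimethylcyclohex-2-en-1-one
Product: 8 (R)-2-(4-isobutoxy-1,3-dimethyl-2-oxocyclohex-3-en-1-yl)acetaldehyde
Conditions: OsO4 (2 mol%), NaIO4, 2,6-lutidine, dioxane–H2O, rt
Reagents that add atoms: sodium periodate, [Na+].[O-]I(=O)(=O)=O (terminal oxidant; the aldehyde oxygen is delivered through OsO4, O=[Os](=O)(=O)=O)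
Why: In this Lemieux–Johnson cleavage the monosubstituted alkene is dihydroxylated far faster than the tetrasubstituted, acceptor-substituted enol ether, and periodate cleaves the diol to the aldehyde without touching C10.

Step 6
Reactants: 8 (R)-2-(4-isobutoxy-1,3-dimethyl-2-oxocyclohex-3-en-1-yl)acetaldehyde
Product: 9 (R)-2-(4-isobutoxy-1,3-dimethyl-2-oxocyclohex-3-en-1-yl)acetic acid
Conditions: NaClO2, NaH2PO4, 2-methyl-2-butene, t-BuOH–H2O, 0 °C → rt
Reagents that add atoms: sodium chlorite, [Na+].[O-]Cl=O
Why: Pinnick oxidation converts the aldehyde into the acid under buffered conditions that should leave the vinylogous ester and the stereocentre intact.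

Step 7
Reactants: 10 ethyl but-2-ynoate
Product: 11 ethyl (E)-3-[dimethyl(phenyl)silyl]but-2-enoate
Conditions: Me2PhSi–Bpin, CuCl (5 mol%), PPh3 (6 mol%), NaOt-Bu (10 mol%), MeOH, THF, 0 °C → rt
Reagents that add atoms: (dimethylphenylsilyl)boronic acid pinacol ester, C[Si](C)(c1ccccc1)B1OC(C)(C)C(C)(C)O1
Why: Copper-catalysed conjugate silylation of the ynoate adds silicon to the β carbon and copper to the α carbon in a syn sense, and protonation of the vinylcopper by methanol gives the (E)-β-silyl enoate.

Step 8
Reactants: 11 ethyl (E)-3-[dimethyl(phenyl)silyl]but-2-enoate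
Product: 12 (E)-3-[dimethyl(phenyl)silyl]but-2-en-1-ol
Conditions: i-Bu2AlH (2.2 equiv), CH2Cl2, −78 → 0 °C; aq. KNaC4H4O6
Reagents that add atoms: none
Why: 1,2-Reduction of the enoate by the aluminium hydride gives the allylic alcohol without touching the vinylsilane, and the alkene geometry is kept.

Step 9
Reactants: 9 (R)-2-(4-isobutoxy-1,3-dimethyl-2-oxocyclohex-3-en-1-yl)acetic acid; 12 (E)-3-[dimethyl(phenyl)silyl]but-2-en-1-ol
Product: 13 (E)-3-[dimethyl(phenyl)silyl]but-2-en-1-yl (R)-2-(4-isobutoxy-1,3-dimethyl-2-oxocyclohex-3-en-1-yl)acetate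
Conditions: DCC, DMAP (cat.), CH2Cl2, 0 °C → rt
Reagents that add atoms: none
Why: Steglich esterification joins the hindered acid to the primary allylic alcohol under neutral conditions that affect neither the enol ether nor the stereocentre.

Step 10
Reactants: 13 (E)-3-[dimethyl(phenyl)silyl]but-2-en-1-yl (R)-2-(4-isobutoxy-1,3-dimethyl-2-oxocyclohex-3-en-1-yl)acetate
Product: 17 3-oxo-14-nordrima-4,7-dien-11-oic acid (9αH; 10β-CH3), via silyl ketene acetal 14 (not isolated), via allylsilane silyl ester 15 (not isolated), via ring B silyl ether 16 (not isolated)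
Conditions: KN(SiMe3)2, Me3SiCl, PhMe, −78 → 70 °C; volatiles removed; CH2Cl2, Me3SiOTf (0.3 equiv), −78 → −20 °C; 0.5 M HCl–THF, 0 °C (one flask)
Reagents that add atoms: water, O
Why: Proposed new method: kinetic enolisation of the ester and O-silylation give the (Z)-silyl ketene acetal 14, whose chair-like [3,3] shift joins C9 to the silicon-bearing alkene carbon C8 and turns the vinylsilane into the tertiary allylsilane 15; silyl triflate then converts the vinylogous ester into a 1-siloxy-3-alkoxyallyl cation, which the allylsilane attacks through its terminal carbon C6 in an anti SE2' sense, the silyl group leaving from C8 so that the alkene returns to C7=C8, and aqueous acid completes the loss of the C5 oxygen and the enol ether hydrolysis to the C4=C5 enone. The closest known reaction types are the Ireland–Claisen rearrangement of 3-silylallyl esters to allylsilanes, the intramolecular Hosomi–Sakurai cyclisation and the Stork–Danheiser transposition; their one-flask union and the use of a silyl-activated vinylogous ester as the acceptor are not precedented. Only ring B is closed, by the C5–C6 bond, in a closure that is 6-endo with respect to the allylsilane double bond and 6-exo-trig with respect to the C5 carbonyl; it is unambiguous because attack through C8 would need a four-membered ring and the β carbon C3 is out of reach. C9 is the only new stereocentre that survives (C5 and C8 both end as sp2 carbons) and is set in the Claisen stage by the adjacent quaternary C10: with the ring carbonyl carbon C5 eclipsing the C9–H bond to avoid allylic strain, the allyl unit should add to the enolate face opposite the ring methylene C1 and on the side of the small methyl group, which gives 9αH. The step needs enolisation of the ester in preference to the γ-hydrogens of the vinylogous ester, which the blocked α' position, the kinetic base and the internal silyl chloride quench should secure, and it needs cyclisation to outrun protodesilylation, which the six-membered transition state and the absence of protic acid before work-up should secure.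

Step 11
Reactants: 17 3-oxo-14-nordrima-4,7-dien-11-oic acid
Product: 19 3-oxodrim-7-en-11-oic acid (5αH; 9αH; 10β-CH3), via dilithium enolate carboxylate 18 (not isolated)
Conditions: Li (3.3 equiv), NH3(l)–THF, t-BuOH (1 equiv), −78 °C; MeI, −78 → −33 °C; aq. NH4Cl, then 1 M HCl
Reagents that add atoms: iodomethane, CI
Why: In this dissolving-metal reduction with reductive alkylation of the enolate, the β-carbanion at C5 is protonated axially from the α face, anti to the angular C10 methyl, which gives the trans ring fusion, and the regiospecific lithium enolate is C-methylated at C4 to complete the gem-dimethyl group, while the isolated C7=C8 alkene and the carboxylate are not reduced.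

Step 12
Reactants: 19 3-oxodrim-7-en-11-oic acid
Product: 20 drim-7-ene-3β,11-diol
Conditions: LiAlH4, THF, 0 °C → reflux; aq. NaOH work-up
Reagents that add atoms: none
Why: Hydride reduction converts the acid into the primary alcohol and attacks the C3 ketone axially from the less hindered α face, opposite the axial 4β- and 10β-methyl groups, which gives the equatorial 3β-alcohol.

Step 13
Reactants: 20 drim-7-ene-3β,11-diol
Product: 21 3β-hydroxydrim-7-en-11-al
Conditions: TEMPO (10 mol%), PhI(OAc)2, CH2Cl2, rt
Reagents that add atoms: none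
Why: The oxoammonium oxidation is selective for the primary alcohol over the hindered secondary one and is not basic, so the C9 stereocentre next to the new aldehyde should be kept.

Step 14
Reactants: 22 (R)-4-methyldihydrofuran-2(3H)-one
Product: 23 ethyl (R)-4-bromo-3-methylbutanoate
Conditions: HBr (gas), EtOH, 0 °C → rt
Reagents that add atoms: hydrogen bromide, Br; ethanol, CCO
Why: Bromide opens the protonated γ-lactone at the O–CH2 carbon (SN2) and the carboxyl is esterified by the solvent (Fischer esterification), so C13 is not involved and keeps its configuration.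

Step 15
Reactants: 23 ethyl (R)-4-bromo-3-methylbutanoate
Product: 24 [(R)-4-ethoxy-2-methyl-4-oxobutyl]triphenylphosphonium bromide
Conditions: PPh3, MeCN, reflux
Reagents that add atoms: triphenylphosphine, c1ccc(cc1)P(c1ccccc1)c1ccccc1
Why: SN2 quaternisation of the phosphine by the primary bromide gives the Wittig salt and leaves the adjacent stereocentre untouched.

Step 16
Reactants: 21 3β-hydroxydrim-7-en-11-al; 24 [(R)-4-ethoxy-2-methyl-4-oxobutyl]triphenylphosphonium bromide
Product: 26 ethyl (11Z,13R)-3β-hydroxylabda-7,11-dien-15-oate, via phosphorus ylide 25 (not isolated)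
Conditions: 24 (2.5 equiv), NaN(SiMe3)2 (2.4 equiv), THF, −78 → 0 °C; then 21, −78 °C → rt
Reagents that add atoms: none
Why: Wittig olefination with the non-stabilised ylide joins C11 to C12 as the (Z)-alkene, the excess ylide covers the free 3-hydroxyl, and the low temperature should keep C9 from epimerising.

Step 17
Reactants: 26 ethyl (11Z,13R)-3β-hydroxylabda-7,11-dien-15-oate
Product: 27 ethyl (13S)-3β-hydroxylabd-7-en-15-oate
Conditions: 2-nitrobenzenesulfonohydrazide, Et3N, CH2Cl2, rt
Reagents that add atoms: none
Why: Diimide made in the flask reduces the 1,2-disubstituted C11=C12 alkene by concerted syn hydrogen transfer much faster than the trisubstituted ring alkene, and no stereocentre is created.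

Step 18
Reactants: 27 ethyl (13S)-3β-hydroxylabd-7-en-15-oate
Product: 28 (13S)-labd-7-ene-3β,15-diol
Conditions: LiAlH4, THF, 0 °C; aq. NaOH work-up
Reagents that add atoms: none
Why: Hydride reduction of the ethyl ester gives the primary C15 alcohol and affects no stereocentre.

Step 19
Reactants: 28 (13S)-labd-7-ene-3β,15-diol
Product: 29 (13S)-labd-7-ene-3β,15-diyl diformate (CNP0137609.1)
Conditions: HCO2H/Ac2O (premixed, 50 °C), then pyridine, CH2Cl2, 0 °C → rt
Reagents that add atoms: acetic formic anhydride, CC(=O)OC=O
Why: The mixed anhydride transfers its formyl group selectively (O-formylation) and is reactive enough for the hindered secondary 3β-alcohol as well as the primary one, with retention at every stereocentre.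

**Compound list**

1 | 2-methylcyclohexane-1,3-dione | CC1C(=O)CCCC1=O | starting material
2 | 3-isobutoxy-2-methylcyclohex-2-en-1-one | CC1=C(OCC(C)C)CCCC1=O | intermediate
3 | lithium 5-isobutoxy-6-methylcyclohexa-1,5-dien-1-olate (α' enolate of 2) | [Li+].[O-]C1=CCCC(OCC(C)C)=C1C | intermediate (not isolated)
4 | 3-isobutoxy-2,6-dimethylcyclohex-2-en-1-one (racemic) | CC1CCC(OCC(C)C)=C(C)C1=O | intermediate
5 | lithium 5-isobutoxy-2,6-dimethylcyclohexa-1,5-dien-1-olate | [Li+].[O-]C1=C(C)CCC(OCC(C)C)=C1C | intermediate (not isolated)
6 | allyl 5-isobutoxy-2,6-dimethylcyclohexa-1,5-dien-1-yl carbonate | C=CCOC(=O)OC1=C(C)CCC(OCC(C)C)=C1C | intermediate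
7 | (R)-6-allyl-3-isobutoxy-2,6-dimethylcyclohex-2-en-1-one | O=C1C(C)=C(OCC(C)C)CC[C@]1(C)CC=C | intermediate
8 | (R)-2-(4-isobutoxy-1,3-dimethyl-2-oxocyclohex-3-en-1-yl)acetaldehyde | O=C1C(C)=C(OCC(C)C)CC[C@]1(C)CC=O | intermediate
9 | (R)-2-(4-isobutoxy-1,3-dimethyl-2-oxocyclohex-3-en-1-yl)acetic acid | O=C1C(C)=C(OCC(C)C)CC[C@]1(C)CC(=O)O | intermediate
10 | ethyl but-2-ynoate | CC#CC(=O)OCC | starting material
11 | ethyl (E)-3-[dimethyl(phenyl)silyl]but-2-enoate | CCOC(=O)/C=C(\C)[Si](C)(C)c1ccccc1 | intermediate
12 | (E)-3-[dimethyl(phenyl)silyl]but-2-en-1-ol | OC/C=C(\C)[Si](C)(C)c1ccccc1 | intermediate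
13 | (E)-3-[dimethyl(phenyl)silyl]but-2-en-1-yl (R)-2-(4-isobutoxy-1,3-dimethyl-2-oxocyclohex-3-en-1-yl)acetate | O=C1C(C)=C(OCC(C)C)CC[C@]1(C)CC(=O)OC/C=C(\C)[Si](C)(C)c1ccccc1 | intermediate
14 | (Z)-trimethylsilyl ketene acetal of 13 (C10 cis to OSiMe3) | O=C1C(C)=C(OCC(C)C)CC[C@]1(C)/C=C(\O[Si](C)(C)C)OC/C=C(\C)[Si](C)(C)c1ccccc1 | intermediate (not isolated)
15 | trimethylsilyl 2-[(R)-4-isobutoxy-1,3-dimethyl-2-oxocyclohex-3-en-1-yl]-3-[dimethyl(phenyl)silyl]-3-methylpent-4-enoate (C9 as in the target; C8 as expected from the chair transition state, of no consequence) | O=C1C(C)=C(OCC(C)C)CC[C@]1(C)[C@@H](C(=O)O[Si](C)(C)C)[C@@](C)([Si](C)(C)c1ccccc1)C=C | intermediate (not isolated)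
16 | trimethylsilyl 5-[dimethyl(phenyl)silyloxy]-3-isobutoxy-14-nordrima-3,7-dien-11-oate (ring B closed; C5 configuration not defined, lost in the next stage) | CC1=CCC2(O[Si](C)(C)c3ccccc3)C(C)=C(OCC(C)C)CC[C@]2(C)[C@H]1C(=O)O[Si](C)(C)C | intermediate (not isolated)
17 | 3-oxo-14-nordrima-4,7-dien-11-oic acid (9αH, 10β-CH3; C4=C5 and C7=C8) | CC1=CCC2=C(C)C(=O)CC[C@]2(C)[C@H]1C(=O)O | intermediate
18 | dilithium salt of the C3 enolate and C11 carboxylate (5αH) | [Li+].[Li+].CC1=CC[C@H]2C(C)=C([O-])CC[C@]2(C)[C@H]1C([O-])=O | intermediate (not isolated)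
19 | 3-oxodrim-7-en-11-oic acid (5αH, 9αH, 10β-CH3) | CC1=CC[C@H]2C(C)(C)C(=O)CC[C@]2(C)[C@H]1C(=O)O | intermediate
20 | drim-7-ene-3β,11-diol | CC1=CC[C@H]2C(C)(C)[C@@H](O)CC[C@]2(C)[C@H]1CO | intermediate
21 | 3β-hydroxydrim-7-en-11-al | CC1=CC[C@H]2C(C)(C)[C@@H](O)CC[C@]2(C)[C@H]1C=O | intermediate
22 | (R)-4-methyldihydrofuran-2(3H)-one | C1[C@H](C)CC(=O)O1 | starting material
23 | ethyl (R)-4-bromo-3-methylbutanoate | BrC[C@H](C)CC(=O)OCC | intermediate
24 | [(R)-4-ethoxy-2-methyl-4-oxobutyl]triphenylphosphonium bromide | [Br-].c1ccc(cc1)[P+](c1ccccc1)(c1ccccc1)C[C@H](C)CC(=O)OCC | intermediate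
25 | ethyl (R)-3-methyl-4-(triphenyl-λ5-phosphanylidene)butanoate (ylide) | c1ccc(cc1)P(c1ccccc1)(c1ccccc1)=C[C@H](C)CC(=O)OCC | intermediate (not isolated)
26 | ethyl (11Z,13R)-3β-hydroxylabda-7,11-dien-15-oate | CC1=CC[C@H]2C(C)(C)[C@@H](O)CC[C@]2(C)[C@H]1/C=C\[C@H](C)CC(=O)OCC | intermediate
27 | ethyl (13S)-3β-hydroxylabd-7-en-15-oate | CC1=CC[C@H]2C(C)(C)[C@@H](O)CC[C@]2(C)[C@H]1CC[C@H](C)CC(=O)OCC | intermediate
28 | (13S)-labd-7-ene-3β,15-diol | CC1=CC[C@H]2C(C)(C)[C@@H](O)CC[C@]2(C)[C@H]1CC[C@H](C)CCO | intermediate
29 | (13S)-labd-7-ene-3β,15-diyl diformate (5αH, 9αH, 10β-CH3) | CC1=CC[C@H]2C(C)(C)[C@@H](OC=O)CC[C@]2(C)[C@H]1CC[C@H](C)CCOC=O | target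

**Totals**

Total step count: 19. Longest linear sequence: 15 steps (1–6, 9–13, 16–19).

**Steps most likely to fail**

Step 10 (Proposed new method). The base may deprotonate the γ-CH2 of the vinylogous ester instead of the ester α-CH2. The [3,3] shift may show poor facial selectivity at C9. The tertiary allylsilane may lose silicon by protonation before it cyclises. The silyl-activated vinylogous ester may be too weak an acceptor. The fallback builds ring B from known reactions, with ring-closing metathesis making C7=C8. It sets out from acid 9. Esterification with tert-butyl 2,2,2-trichloroacetimidate (BF3·OEt2 cat.) would give tert-butyl (R)-2-(4-isobutoxy-1,3-dimethyl-2-oxocyclohex-3-en-1-yl)acetate F1. Palladium-catalysed α-alkenylation of its lithium enolate with 2-bromopropene (Pd(dba)2, P(t-Bu)3, LiN(SiMe3)2, PhMe) would make the C8–C9 bond and give the α-isopropenyl ester F2. Stork–Danheiser addition of allylmagnesium bromide to the vinylogous ester carbonyl, followed by aqueous HCl, would make the C5–C6 bond and give the 5-allyl enone F3. Ring-closing metathesis with the second-generation Grubbs catalyst, RuCl2(=CHPh)(H2IMes)(PCy3), would close ring B to the tert-butyl ester F4, at which stage C9 epimers can be separated. CF3CO2H would then release acid 17, where the route is rejoined.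

Step 11. The carboxylate may pass a proton to the enolate so that C-methylation is lost. The doubly allylic C6 hydrogens may be removed by amide, which moves the C7=C8 alkene into conjugation and leads to over-reduction. The enolate may equilibrate and be methylated at C2. The fallback takes the acid function out of the reduction. It sets out from 17. Methylation with Me3SiCHN2 (MeOH–PhMe) would give methyl 3-oxo-14-nordrima-4,7-dien-11-oate F5. Li/NH3 reduction of this neutral ester with MeI quench would give methyl 3-oxodrim-7-en-11-oate F6. LiAlH4 then reduces F6 to diol 20, where the route is rejoined.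

Step 16. The basic ylide may epimerise C9 of the β,γ-unsaturated aldehyde or move the C7=C8 alkene into conjugation with it, and the hindered aldehyde may react slowly. The fallback joins C11 to C12 at the sp3 level and avoids the aldehyde. It sets out from diol 20. Selective iodination of the primary alcohol (I2, PPh3, imidazole) would give 11-iododrim-7-en-3β-ol F7. Zinc insertion into bromo ester 23 (Zn, LiCl, THF) would give [(R)-4-ethoxy-2-methyl-4-oxobutyl]zinc bromide F8. Nickel-catalysed alkyl–alkyl Negishi coupling of F7 with F8 (Ni(cod)2, s-Bu-Pybox, DMA) would give ester 27 directly, where the route is rejoined; steps 13, 16 and 17 are then not needed.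

Further compounds
F1 | step 10 | tert-butyl (R)-2-(4-isobutoxy-1,3-dimethyl-2-oxocyclohex-3-en-1-yl)acetate | O=C1C(C)=C(OCC(C)C)CC[C@]1(C)CC(=O)OC(C)(C)C
F2 | step 10 | tert-butyl 2-[(R)-4-isobutoxy-1,3-dimethyl-2-oxocyclohex-3-en-1-yl]-3-methylbut-3-enoate (C9 as in the target) | O=C1C(C)=C(OCC(C)C)CC[C@]1(C)[C@@H](C(=O)OC(C)(C)C)C(C)=C
F3 | step 10 | tert-butyl 2-[(R)-2-allyl-1,3-dimethyl-4-oxocyclohex-2-en-1-yl]-3-methylbut-3-enoate | C=CCC1=C(C)C(=O)CC[C@]1(C)[C@@H](C(=O)OC(C)(C)C)C(C)=C
F4 | step 10 | tert-butyl 3-oxo-14-nordrima-4,7-dien-11-oate | CC1=CCC2=C(C)C(=O)CC[C@]2(C)[C@H]1C(=O)OC(C)(C)C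
F5 | step 11 | methyl 3-oxo-14-nordrima-4,7-dien-11-oate | CC1=CCC2=C(C)C(=O)CC[C@]2(C)[C@H]1C(=O)OC
F6 | step 11 | methyl 3-oxodrim-7-en-11-oate | CC1=CC[C@H]2C(C)(C)C(=O)CC[C@]2(C)[C@H]1C(=O)OC
F7 | step 16 | 11-iododrim-7-en-3β-ol | CC1=CC[C@H]2C(C)(C)[C@@H](O)CC[C@]2(C)[C@H]1CI
F8 | step 16 | [(R)-4-ethoxy-2-methyl-4-oxobutyl]zinc bromide | Br[Zn]C[C@H](C)CC(=O)OCC
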